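**Plan**
1. Retrosynthesis: cut the aryl–vinyl bond of the p-coumarate (Heck) and the C6–O acyl bond, then C6–H (hydride) and C5–H (kinetic protonation), which leads back to the conjugated enone (7S,10R)-eudesm-4-en-6-one.
2. Ring B (C5–C6–C7–C8–C9–C10) is cut at C6–C7 and C7–C8: taking out C7 with its isopropyl group leaves a cyclopentanone (C5, C6, C8, C9, C10) fused to ring A. Ring A is cut at C4=C5 (aldol) and at the quaternary C10–C1 bond (conjugate addition to 3-methylcyclopent-2-enone).
3. Forward order: five-membered ring with C10 set → ring A by aldol condensation → ring B by one-carbon ring expansion with 1-diazo-2-methylpropane → C3=C4 alkene, C5 and C6 → acrylate → Heck arylation.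
4. Enabling feature: the C6 oxygen lies between ring-fusion C5 and the isopropyl-bearing C7, so a C6 ketone with CH(i-Pr) as α-carbon is the retron of a diazoalkane insertion into the C6–C8 acyl–methylene bond. The C4=C5 enone of ring A makes the other acyl bond (C6–C5) an sp2 bond that should not migrate.
5. Stereochemistry: C10 from the chiral copper catalyst; C7 by equilibration (equatorial isopropyl); C5 by protonation of the dienolate anti to the C10 methyl; C6 by hydride attack anti to the axial C10 methyl.

Key step: step 4

Remark: eudesmane numbers are used for ring atoms (ring A: C1–C5, C10; ring B: C5–C10). The target is read as (5R,6R,7S,10R), a trans-decalin with 10β-methyl, 5α-H, axial 6β-acyloxy and equatorial 7β-isopropyl. In step 1 the ligand antipode that gives (R)-5 is assumed to be used.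

**Step 1**
Reactants: 1 2-(3-bromopropyl)-2-methyl-1,3-dioxolane; 2 3-methylcyclopent-2-en-1-one
Product: 5 (3R)-3-methyl-3-[3-(2-methyl-1,3-dioxolan-2-yl)propyl]cyclopentan-1-one, via Grignard reagent 3 (not isolated), via magnesium enolate 4 (not isolated)
Conditions: Mg, Et2O, 35 °C; then added slowly to 2, Cu(OTf)2 (3 mol %), C2-symmetric chiral imidazolinium chloride (carbene precursor, 4 mol %), Et2O, −30 °C; aq NH4Cl
Reagents that add atoms: none
Why: Copper-catalysed asymmetric conjugate addition of a Grignard reagent to a β-methyl cyclic enone, in which the chiral carbene–copper complex should choose the enone face and so set the quaternary centre C10 as (R); the dioxolane is inert to the organometallic.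

**Step 2**
Reactants: 5 (3R)-3-methyl-3-[3-(2-methyl-1,3-dioxolan-2-yl)propyl]cyclopentan-1-one
Product: 7 (3aR)-3a,7-dimethyl-2,3,3a,4,5,6-hexahydro-1H-inden-1-one, via diketone 6 (not isolated)
Conditions: TsOH·H2O (10 mol %), THF/H2O, 50 °C; then KOH (0.5 equiv), MeOH, 65 °C
Reagents that add atoms: none
Why: Acid hydrolysis of the dioxolane followed by base-mediated intramolecular aldol condensation (C5 enolate onto the C4 methyl ketone, six-membered ring A) should funnel under thermodynamic control to the fused conjugated enone, with the non-enolisable C10 unchanged.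

**Step 3**
Reactants: 8 2-methylpropanal; 9 4-methylbenzenesulfonohydrazide
Product: 10 N'-(2-methylpropylidene)-4-methylbenzenesulfonohydrazide
Conditions: MeOH, 23 °C
Reagents that add atoms: none
Why: Condensation of the aldehyde with the sulfonyl hydrazide should give the crystalline tosylhydrazone, the diazoalkane precursor for a Bamford–Stevens reaction.

**Step 4**
Reactants: 7 (3aR)-3a,7-dimethyl-2,3,3a,4,5,6-hexahydro-1H-inden-1-one; 10 N'-(2-methylpropylidene)-4-methylbenzenesulfonohydrazide
Product: 14 (2S,4aR)-4a,8-dimethyl-2-(propan-2-yl)-3,4,4a,5,6,7-hexahydronaphthalen-1(2H)-one, via hydrazone sodium salt 11 (not isolated), via 1-diazo-2-methylpropane 12 (not isolated), via C7-epimeric ketone 13 (not isolated)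
Conditions: 10, NaOMe (1.0 equiv), MeOH, evaporate; dry salt at 90–110 °C/0.1 mmHg, distillate trapped in toluene at −78 °C and used at once; added to 7, Sc(OTf)3 (10 mol %), toluene, −78 → −30 °C; then NaOMe (0.3 equiv), MeOH, 23 °C
Reagents that add atoms: none
Why: Sc(OTf)3 activates the C6 carbonyl of 7, the nucleophilic carbon of 12 adds to it, and in the resulting β-alkoxy diazonium betaine the C6–C8 bond antiperiplanar to the C–N2 bond shifts to the diazo carbon as N2 leaves, so that CH(i-Pr) (C7) is inserted between C6 and C8 and the five-membered ring (C5, C6, C8, C9, C10) becomes ring B. The closest known reaction type is the Lewis acid-catalysed diazoalkane–ketone homologation (Tiffeneau–Demjanov-type ring expansion), known for cycloalkanones with monosubstituted non-stabilised diazoalkanes and for conjugated cyclic enones, where the saturated α-carbon migrates. No ring is closed by cyclisation: ring B arises by the 1,2-shift (one-carbon insertion) and ring A is untouched. The new stereocentre C7 forms without control and is then set thermodynamically by NaOMe through the C6/C7 enolate, the isopropyl group settling equatorial (7S, β) on the rigid octalone with its axial C10 methyl; C10 is not involved. The step needs migration of the sp3 methylene C8 and not of the alkenyl carbon C5, 1,2-addition and not dipolar cycloaddition, and a single homologation: the fully substituted, conjugated C5 (whose shift would break the enone and crowd the new bond) and the shielded tetrasubstituted C4=C5 bond should secure the first two, and the α-branched, more hindered ketone 13 should resist a second insertion.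

**Step 5**
Reactants: 14 (2S,4aR)-4a,8-dimethyl-2-(propan-2-yl)-3,4,4a,5,6,7-hexahydronaphthalen-1(2H)-one
Product: 16 (2S,4aR,8aR)-4a,8-dimethyl-2-(propan-2-yl)-3,4,4a,5,6,8a-hexahydronaphthalen-1(2H)-one, via potassium dienolate 15 (not isolated)
Conditions: KOt-Bu (5 equiv), t-BuOH/THF, 23 °C, argon; poured into cold 10% aq AcOH; crude product used at once
Reagents that add atoms: none
Why: Base-mediated deconjugation, in which excess KOt-Bu should convert the enone into the extended dienolate with the more substituted endocyclic C3=C4 bond and kinetic protonation by AcOH occurs at the α-carbon C5 from the face anti to the angular C10 methyl, giving the trans ring fusion (5α-H) and leaving C7 untouched.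

**Step 6**
Reactants: 16 (2S,4aR,8aR)-4a,8-dimethyl-2-(propan-2-yl)-3,4,4a,5,6,8a-hexahydronaphthalen-1(2H)-one
Product: 17 (1R,2S,4aR,8aR)-4a,8-dimethyl-2-(propan-2-yl)-1,2,3,4,4a,5,6,8a-octahydronaphthalen-1-ol
Conditions: LiAlH4, Et2O, −78 → 0 °C; H2O
Reagents that add atoms: none
Why: Hydride reduction of the ketone, in which the axial C10 methyl shields the β face of C6 so that hydride should add from the α face and give the axial 6β-alcohol (6R).

**Step 7**
Reactants: 17 (1R,2S,4aR,8aR)-4a,8-dimethyl-2-(propan-2-yl)-1,2,3,4,4a,5,6,8a-octahydronaphthalen-1-ol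
Product: 18 (1R,2S,4aR,8aR)-4a,8-dimethyl-2-(propan-2-yl)-1,2,3,4,4a,5,6,8a-octahydronaphthalen-1-yl prop-2-enoate
Conditions: acryloyl chloride, i-Pr2NEt, DMAP (10 mol %), CH2Cl2, 0 → 23 °C
Reagents that add atoms: acryloyl chloride, C=CC(Cl)=O
Why: DMAP-catalysed acylation (acylpyridinium transfer) with the small, reactive acid chloride should esterify the hindered axial alcohol with retention at C6.

**Step 8**
Reactants: 18 (1R,2S,4aR,8aR)-4a,8-dimethyl-2-(propan-2-yl)-1,2,3,4,4a,5,6,8a-octahydronaphthalen-1-yl prop-2-enoate; 19 4-iodophenol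
Product: 20 (1R,2S,4aR,8aR)-4a,8-dimethyl-2-(propan-2-yl)-1,2,3,4,4a,5,6,8a-octahydronaphthalen-1-yl (2E)-3-(4-hydroxyphenyl)prop-2-enoate
Conditions: Pd(OAc)2 (5 mol %), Et3N, DMF, 80 °C
Reagents that add atoms: none
Why: Mizoroki–Heck reaction, in which oxidative addition of the aryl iodide, syn insertion at the β-carbon of the acrylate and syn β-hydride elimination should give the (E)-cinnamate, while the free phenol and the hindered trisubstituted C3=C4 bond do not take part.

**Compound list**
1 | 2-(3-bromopropyl)-2-methyl-1,3-dioxolane | CC1(CCCBr)OCCO1 | starting material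
2 | 3-methylcyclopent-2-en-1-one | CC1=CC(=O)CC1 | starting material
3 | [3-(2-methyl-1,3-dioxolan-2-yl)propyl]magnesium bromide | CC1(CCC[Mg]Br)OCCO1 | intermediate
4 | bromomagnesium enolate of 5 (C5=C6 enolate) | C[C@@]1(CCCC2(C)OCCO2)CCC(O[Mg]Br)=C1 | intermediate
5 | (3R)-3-methyl-3-[3-(2-methyl-1,3-dioxolan-2-yl)propyl]cyclopentan-1-one | C[C@@]1(CCCC2(C)OCCO2)CCC(=O)C1 | intermediate
6 | (3R)-3-methyl-3-(4-oxopentyl)cyclopentan-1-one | C[C@@]1(CCCC(C)=O)CCC(=O)C1 | intermediate
7 | (3aR)-3a,7-dimethyl-2,3,3a,4,5,6-hexahydro-1H-inden-1-one | CC1=C2C(=O)CC[C@@]2(C)CCC1 | intermediate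
8 | 2-methylpropanal | CC(C)C=O | starting material
9 | 4-methylbenzenesulfonohydrazide | Cc1ccc(cc1)S(=O)(=O)NN | starting material
10 | N'-(2-methylpropylidene)-4-methylbenzenesulfonohydrazide | CC(C)/C=N/NS(=O)(=O)c1ccc(C)cc1 | intermediate
11 | sodium salt of 10 | CC(C)/C=N/[N-]S(=O)(=O)c1ccc(C)cc1.[Na+] | intermediate
12 | 1-diazo-2-methylpropane | CC(C)C=[N+]=[N-] | intermediate
13 | (4aR)-4a,8-dimethyl-2-(propan-2-yl)-3,4,4a,5,6,7-hexahydronaphthalen-1(2H)-one, mixture of C7 epimers | CC1=C2C(=O)C(C(C)C)CC[C@@]2(C)CCC1 | intermediate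
14 | (2S,4aR)-4a,8-dimethyl-2-(propan-2-yl)-3,4,4a,5,6,7-hexahydronaphthalen-1(2H)-one, (7S,10R)-eudesm-4-en-6-one | CC1=C2C(=O)[C@H](C(C)C)CC[C@@]2(C)CCC1 | intermediate
15 | potassium (7S,10R)-eudesma-3,5-dien-6-olate | CC1=CCC[C@]2(C)CC[C@@H](C(C)C)C([O-])=C12.[K+] | intermediate
16 | (2S,4aR,8aR)-4a,8-dimethyl-2-(propan-2-yl)-3,4,4a,5,6,8a-hexahydronaphthalen-1(2H)-one, 5α-H eudesm-3-en-6-one | CC1=CCC[C@]2(C)CC[C@@H](C(C)C)C(=O)[C@@H]12 | intermediate
17 | (1R,2S,4aR,8aR)-4a,8-dimethyl-2-(propan-2-yl)-1,2,3,4,4a,5,6,8a-octahydronaphthalen-1-ol, eudesm-3-en-6β-ol | CC1=CCC[C@]2(C)CC[C@@H](C(C)C)[C@@H](O)[C@@H]12 | intermediate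
18 | (1R,2S,4aR,8aR)-4a,8-dimethyl-2-(propan-2-yl)-1,2,3,4,4a,5,6,8a-octahydronaphthalen-1-yl prop-2-enoate | CC1=CCC[C@]2(C)CC[C@@H](C(C)C)[C@@H](OC(=O)C=C)[C@@H]12 | intermediate
19 | 4-iodophenol | Oc1ccc(I)cc1 | starting material
20 | (1R,2S,4aR,8aR)-4a,8-dimethyl-2-(propan-2-yl)-1,2,3,4,4a,5,6,8a-octahydronaphthalen-1-yl (2E)-3-(4-hydroxyphenyl)prop-2-enoate | CC1=CCC[C@]2(C)CC[C@@H](C(C)C)[C@@H](OC(=O)/C=C/c3ccc(O)cc3)[C@@H]12 | target

**Step count**
Total steps: 8. Longest linear sequence: 7 steps (1, 2, 4, 5, 6, 7, 8); step 3 is a one-step side branch.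

**Steps most likely to fail**

Step 4. The alkenyl carbon C5 may migrate in place of the C8 methylene, or the non-stabilised diazoalkane may be lost (dipolar cycloaddition, azine formation, 1,2-hydride shift) before it adds to the hindered conjugated carbonyl. The fallback sets out from 7 and fixes the regiochemistry by construction. Kinetic deprotonation at C8 (LiN(i-Pr)2, THF, −78 °C) and silylation with Me3SiCl should give the cross-conjugated silyl dienol ether F1. Dibromocarbene (CHBr3, KOt-Bu, pentane, −30 °C) should add to its electron-rich C6=C8 bond to give the siloxy dibromocyclopropane F2. On warming, F2 should open at the ring-fusion C6–C8 bond to the ring-enlarged 2-bromo dienone F3, so ring B again arises by one-carbon ring expansion. Suzuki–Miyaura coupling of F3 with isopropenylboronic acid pinacol ester (Pd(PPh3)4, K3PO4, dioxane/H2O, 80 °C) should give the isopropenyl dienone F4. Hydrogenation (H2, Pd/C, EtOAc) should saturate the isopropenyl and C7=C8 bonds and spare the tetrasubstituted C4=C5 bond. This returns to the route at 13 and, after the same NaOMe equilibration, at 14.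

Step 5. Deprotonation may occur at the C4 methyl in place of C3, the dienolate may be protonated at C3 or from the β face, and the product may reconjugate during work-up. The fallback sets out from 14. Acid-equilibrated enol acetylation (isopropenyl acetate, TsOH cat., reflux) should give the endocyclic dienol acetate F5. Treatment with NaBH4 in EtOH/THF (0 → 23 °C) cleaves the enol ester; the dienolate is protonated at C5 by the solvent and the β,γ-unsaturated ketone is reduced in the same flask before it can reconjugate. This returns to the route at 17.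

Step 1. Facial discrimination may be low, and 1,2-addition may compete, when the functionalised Grignard reagent adds to the five-membered β-methyl enone. The fallback sets out from 1 and reverses the roles of the two substituents at C10. Grignard reagent 3 is added to commercial 3-ethoxycyclopent-2-en-1-one (THF, 0 °C) to give the tertiary allylic alcohol F6. On brief cold dilute HCl, F6 loses ethanol with carbonyl transposition (Stork–Danheiser sequence) to the β-substituted enone F7. Copper-catalysed asymmetric conjugate addition of AlMe3 (Cu(OTf)2, chiral carbene ligand added as its imidazolinium salt, Et2O, −30 °C; ligand antipode chosen for the R product) then returns to the route at 5.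

**Further compounds**
F1 | step 4 | trimethyl{[(3aR)-3a,7-dimethyl-3a,4,5,6-tetrahydro-3H-inden-1-yl]oxy}silane | CC1=C2C(O[Si](C)(C)C)=CC[C@@]2(C)CCC1
F2 | step 4 | dibromocarbene adduct of F1 (CBr2 bridging C6 and C8, siloxy group on C6) | CC1=C2C3(O[Si](C)(C)C)C(Br)(Br)C3C[C@@]2(C)CCC1
F3 | step 4 | (4aR)-2-bromo-4a,8-dimethyl-4a,5,6,7-tetrahydronaphthalen-1(4H)-one | CC1=C2C(=O)C(Br)=CC[C@@]2(C)CCC1
F4 | step 4 | (4aR)-4a,8-dimethyl-2-(prop-1-en-2-yl)-4a,5,6,7-tetrahydronaphthalen-1(4H)-one | CC1=C2C(=O)C(C(C)=C)=CC[C@@]2(C)CCC1
F5 | step 5 | (2S,4aR)-4a,8-dimethyl-2-(propan-2-yl)-2,3,4,4a,5,6-hexahydronaphthalen-1-yl acetate | CC1=CCC[C@]2(C)CC[C@@H](C(C)C)C(OC(C)=O)=C12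
F6 | step 1 | 3-ethoxy-1-[3-(2-methyl-1,3-dioxolan-2-yl)propyl]cyclopent-2-en-1-ol | CCOC1=CC(O)(CCCC2(C)OCCO2)CC1
F7 | step 1 | 3-[3-(2-methyl-1,3-dioxolan-2-yl)propyl]cyclopent-2-en-1-one | O=C1CCC(CCCC2(C)OCCO2)=C1
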